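**Retrosynthetic overview** (terpenoid locants: C1 lactone carbonyl, C2=C3 ring olefin, C4 ring stereocentre, C5–C20 chain, C24 on C7, C25 on C3)

1. Hippolide F ⇒ its C24 silyl ether; the last step is only a desilylation.
2. Butenolide (the only ring, closed in the penultimate step) ⇒ a (2Z)-4-hydroxy seco ester whose C1 ester closes onto O4 across the 2Z olefin, the lactonisation presumed to form the ring in the sponge. The seco ester is generated as its chromium alkoxide by an asymmetric Nozaki–Hiyama–Kishi union of a C20 β,γ-unsaturated aldehyde with methyl (Z)-4-hydroxy-3-iodobut-2-enoate, which makes C3–C4 and sets 4R.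
3. Aldehyde ⇒ Still Z-selective Wittig reaction (C6=C7, CH2O cis to C5) of an α-silyloxy ketone with a dioxolanylethyl ylide, then acetal hydrolysis.
4. Ketone ⇒ (2E,6E)-farnesyl bromide + the enolate of silyloxyacetone (C8–C9), then SeO2 oxidation of the terminal E-methyl group (C20–OH).
5. Iodo enoate ⇒ anti hydroiodination of methyl 4-hydroxybut-2-ynoate.

Assumption: the (S)-configured oxazoline–sulfonamide ligand is taken to deliver the alkenyl group to the Si face of the aldehyde (4R); if a Mosher check shows the opposite sense, its enantiomer is used with no other change.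

**Step 1**
Reactants: 1 1-[(tert-butyldimethylsilyl)oxy]propan-2-one; 2 (2E,6E)-farnesyl bromide
Product: 4 (5E,9E)-1-[(tert-butyldimethylsilyl)oxy]-6,10,14-trimethylpentadeca-5,9,13-trien-2-one, via lithium enolate 3 (not isolated)
Conditions: LiN(iPr)2 (1.5 equiv), 1 (1.6 equiv), THF, −78 °C; then 2 (1.0 equiv), DMPU, −78 → −30 °C
Reagents that add atoms: none
Why: Kinetic deprotonation takes place on the methyl side, away from the bulky non-chelating silyloxy group, and the enolate is C-alkylated by the primary allylic bromide (SN2 enolate alkylation) without touching the 2E,6E olefins.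

**Step 2**
Reactants: 4 (5E,9E)-1-[(tert-butyldimethylsilyl)oxy]-6,10,14-trimethylpentadeca-5,9,13-trien-2-one
Product: 5 (5E,9E,13E)-1-[(tert-butyldimethylsilyl)oxy]-15-hydroxy-6,10,14-trimethylpentadeca-5,9,13-trien-2-one
Conditions: SeO2 (0.3 equiv), t-BuOOH (70% aq., 3 equiv), salicylic acid (0.1 equiv), CH2Cl2, 0 °C → rt, stopped near 60% conversion, 4 recycled
Reagents that add atoms: tert-butyl hydroperoxide, CC(C)(C)OO; selenium dioxide (catalytic oxygen carrier), O=[Se]=O
Why: Sharpless-type catalytic SeO2 allylic oxidation (ene reaction, then 2,3-sigmatropic shift) attacks the most accessible terminal olefin at its E-methyl group and gives the E allylic alcohol, as in the ω-hydroxylation of farnesyl and geranylgeranyl esters, while the α-silyloxy ketone is inert at room temperature.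

**Step 3**
Reactants: 5 (5E,9E,13E)-1-[(tert-butyldimethylsilyl)oxy]-15-hydroxy-6,10,14-trimethylpentadeca-5,9,13-trien-2-one; 6 [2-(1,3-dioxolan-2-yl)ethyl]triphenylphosphonium bromide
Product: 8 (2E,6E,10E,14Z)-14-{[(tert-butyldimethylsilyl)oxy]methyl}-16-(1,3-dioxolan-2-yl)-2,6,10-trimethylhexadeca-2,6,10,14-tetraen-1-ol, via phosphonium ylide 7 (not isolated)
Conditions: 6 (3.0 equiv), KN(SiMe3)2 (2.9 equiv), THF, 0 °C; then 5, −78 °C → rt
Reagents that add atoms: none
Why: Wittig olefination of an α-alkoxy (here α-silyloxy) ketone with a non-stabilised ylide is the Still Z-selective variant, which places the CH2O group cis to the incoming chain (the solution used for the same motif in plaunotol), and the excess ylide covers the free hydroxyl.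

**Step 4**
Reactants: 8 (2E,6E,10E,14Z)-14-{[(tert-butyldimethylsilyl)oxy]methyl}-16-(1,3-dioxolan-2-yl)-2,6,10-trimethylhexadeca-2,6,10,14-tetraen-1-ol
Product: 9 (3Z,7E,11E,15E)-4-{[(tert-butyldimethylsilyl)oxy]methyl}-17-hydroxy-8,12,16-trimethylheptadeca-3,7,11,15-tetraenal
Conditions: Ce(OTf)3 (0.3 equiv), MeNO2 saturated with H2O, rt; aldehyde used at once
Reagents that add atoms: water, O
Why: Lewis acid-catalysed acetal hydrolysis at nearly neutral pH spares the allylic silyl ether and avoids acid- or base-promoted migration of the β,γ-double bond into conjugation.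

**Step 5**
Reactants: 10 methyl 4-hydroxybut-2-ynoate
Product: 11 methyl (2Z)-4-hydroxy-3-iodobut-2-enoate
Conditions: NaI (1.6 equiv), AcOH (2.5 equiv), MeCN, 70 °C
Reagents that add atoms: sodium iodide, [Na+].[I-]
Why: Conjugate hydroiodination of an ynoate is an anti addition that puts iodine cis to the ester (Z), the geometry needed for ring closure, and any E isomer lactonises to 4-iodofuranone and is removed on silica.

**Step 6**
Reactants: 9 (3Z,7E,11E,15E)-4-{[(tert-butyldimethylsilyl)oxy]methyl}-17-hydroxy-8,12,16-trimethylheptadeca-3,7,11,15-tetraenal; 11 methyl (2Z)-4-hydroxy-3-iodobut-2-enoate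
Product: 14 (5R)-5-[(2Z,6E,10E,14E)-3-{[(tert-butyldimethylsilyl)oxy]methyl}-16-hydroxy-7,11,15-trimethylhexadeca-2,6,10,14-tetraen-1-yl]-4-(hydroxymethyl)furan-2(5H)-one, via alkenylchromium dichloride 12 (not isolated), via dichlorochromium alkoxide of the seco ester 13 (not isolated)
Conditions: CrCl2 (4.0 equiv), (S)-N-[2-(4-isopropyl-4,5-dihydrooxazol-2-yl)-6-methylphenyl]methanesulfonamide (4.4 equiv), Et3N (4.0 equiv), THF, rt, 1 h; then NiCl2 (0.1 equiv), 9 (1 equiv), 11 (2 equiv), rt; aq. ethylenediamine work-up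
Reagents that add atoms: none
Why: Asymmetric Nozaki–Hiyama–Kishi coupling, in which zerovalent nickel inserts into the C–I bond with retention, transmetalation gives an alkenyl derivative of trivalent chromium that adds to the Si face of the aldehyde under control of the chiral sulfonamide ligand (setting C4 as R), and the alkoxide, held cis to the ester, lactonises with loss of methoxide exactly as the (2Z)-4-hydroxy seco acid is presumed to close in nature, while the trans CH2OH cannot compete and organochromium reagents tolerate the free hydroxyls.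

**Step 7**
Reactants: 14 (5R)-5-[(2Z,6E,10E,14E)-3-{[(tert-butyldimethylsilyl)oxy]methyl}-16-hydroxy-7,11,15-trimethylhexadeca-2,6,10,14-tetraen-1-yl]-4-(hydroxymethyl)furan-2(5H)-one
Product: 15 hippolide F, (5R)-5-[(2Z,6E,10E,14E)-16-hydroxy-3-(hydroxymethyl)-7,11,15-trimethylhexadeca-2,6,10,14-tetraen-1-yl]-4-(hydroxymethyl)furan-2(5H)-one
Conditions: camphorsulfonic acid (0.1 equiv), MeOH/CH2Cl2 (1:1), 0 °C; NaHCO3 quench
Reagents that add atoms: none
Why: Acid-catalysed methanolysis of a primary silyl ether (desilylation) is mild enough to leave the allylic alcohols alone and, being non-basic, cannot epimerise the γ-stereocentre of the butenolide.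

**Compound list**

1 | 1-[(tert-butyldimethylsilyl)oxy]propan-2-one | CC(=O)CO[Si](C)(C)C(C)(C)C | starting material
2 | (2E,6E)-farnesyl bromide, (2E,6E)-1-bromo-3,7,11-trimethyldodeca-2,6,10-triene | CC(C)=CCC/C(C)=C/CC/C(C)=C/CBr | starting material
3 | lithium 3-[(tert-butyldimethylsilyl)oxy]prop-1-en-2-olate (lithium enolate of 1, not isolated) | [Li+].[O-]C(=C)CO[Si](C)(C)C(C)(C)C | intermediate
4 | (5E,9E)-1-[(tert-butyldimethylsilyl)oxy]-6,10,14-trimethylpentadeca-5,9,13-trien-2-one | CC(C)=CCC/C(C)=C/CC/C(C)=C/CCC(=O)CO[Si](C)(C)C(C)(C)C | intermediate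
5 | (5E,9E,13E)-1-[(tert-butyldimethylsilyl)oxy]-15-hydroxy-6,10,14-trimethylpentadeca-5,9,13-trien-2-one | C/C(=C\CC/C(C)=C/CC/C(C)=C/CCC(=O)CO[Si](C)(C)C(C)(C)C)CO | intermediate
6 | [2-(1,3-dioxolan-2-yl)ethyl]triphenylphosphonium bromide | [Br-].C1COC(CC[P+](c2ccccc2)(c2ccccc2)c2ccccc2)O1 | starting material
7 | [2-(1,3-dioxolan-2-yl)ethylidene]triphenylphosphorane (ylide, not isolated) | C1COC(C[CH-][P+](c2ccccc2)(c2ccccc2)c2ccccc2)O1 | intermediate
8 | (2E,6E,10E,14Z)-14-{[(tert-butyldimethylsilyl)oxy]methyl}-16-(1,3-dioxolan-2-yl)-2,6,10-trimethylhexadeca-2,6,10,14-tetraen-1-ol | C/C(=C\CC/C(C)=C/CC/C(C)=C/CC/C(=C/CC1OCCO1)CO[Si](C)(C)C(C)(C)C)CO | intermediate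
9 | (3Z,7E,11E,15E)-4-{[(tert-butyldimethylsilyl)oxy]methyl}-17-hydroxy-8,12,16-trimethylheptadeca-3,7,11,15-tetraenal | C/C(=C\CC/C(C)=C/CC/C(C)=C/CC/C(=C/CC=O)CO[Si](C)(C)C(C)(C)C)CO | intermediate
10 | methyl 4-hydroxybut-2-ynoate | COC(=O)C#CCO | starting material
11 | methyl (2Z)-4-hydroxy-3-iodobut-2-enoate | COC(=O)/C=C(\I)CO | intermediate
12 | methyl (2Z)-3-(dichlorochromio)-4-hydroxybut-2-enoate (alkenylchromium dichloride, chromium cis to the ester, not isolated) | COC(=O)/C=C(\[Cr](Cl)Cl)CO | intermediate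
13 | dichlorochromium alkoxide of methyl (2Z,4R,6Z,10E,14E,18E)-7-{[(tert-butyldimethylsilyl)oxy]methyl}-4,20-dihydroxy-3-(hydroxymethyl)-11,15,19-trimethylicosa-2,6,10,14,18-pentaenoate (seco ester, not isolated) | C/C(=C\CC/C(C)=C/CC/C(C)=C/CC/C(=C/C[C@@H](O[Cr](Cl)Cl)/C(CO)=C\C(=O)OC)CO[Si](C)(C)C(C)(C)C)CO | intermediate
14 | (5R)-5-[(2Z,6E,10E,14E)-3-{[(tert-butyldimethylsilyl)oxy]methyl}-16-hydroxy-7,11,15-trimethylhexadeca-2,6,10,14-tetraen-1-yl]-4-(hydroxymethyl)furan-2(5H)-one | C/C(=C\CC/C(C)=C/CC/C(C)=C/CC/C(=C/C[C@H]1OC(=O)C=C1CO)CO[Si](C)(C)C(C)(C)C)CO | intermediate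
15 | hippolide F, (5R)-5-[(2Z,6E,10E,14E)-16-hydroxy-3-(hydroxymethyl)-7,11,15-trimethylhexadeca-2,6,10,14-tetraen-1-yl]-4-(hydroxymethyl)furan-2(5H)-one | C/C(=C\CC/C(C)=C/CC/C(C)=C/CC/C(=C/C[C@H]1OC(=O)C=C1CO)CO)CO | target

**Step count**

Total steps: 7. Longest linear sequence: 6 (steps 1, 2, 3, 4, 6, 7 from farnesyl bromide); step 5 is a one-step side branch.

**Steps most likely to fail, with fallbacks**

Step 6. The risks are a modest ee with an unbranched, enolisable aldehyde, migration of the β,γ-double bond, and Z to E leakage of the alkenyl metal. The fallback sets out from aldehyde 9 and separates the stereo-setting from the ring closure. Me2Zn with the ProPhenol ligand (enantiomer giving the R carbinol; toluene, 4 °C) adds methyl propiolate to 9 and gives methyl (4R,6Z,10E,14E,18E)-7-{[(tert-butyldimethylsilyl)oxy]methyl}-4,20-dihydroxy-11,15,19-trimethylicosa-6,10,14,18-tetraen-2-ynoate F1. Syn carbocupration with the cuprate (CH3OCH2OCH2)2CuLi, made from Bu3SnCH2OCH2OCH3, n-BuLi and CuBr·SMe2 (THF, −78 °C), puts the new CH2O group on C3 and leaves the C4 alkoxide cis to the ester. Lactonisation then gives (5R)-5-[(2Z,6E,10E,14E)-3-{[(tert-butyldimethylsilyl)oxy]methyl}-16-hydroxy-7,11,15-trimethylhexadeca-2,6,10,14-tetraen-1-yl]-4-[(methoxymethoxy)methyl]furan-2(5H)-one F2. Me2BBr (CH2Cl2, −78 °C) cleaves the methoxymethyl ether and the route is rejoined at 14.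

Step 4. The risks are loss of the allylic silyl ether and conjugation of the 3-enal during acetal cleavage. The fallback sets out from hydroxy ketone 5 and reaches the aldehyde by oxidation instead of hydrolysis, which requires the terminal hydroxyl to be capped. TBSCl and imidazole give (5E,9E,13E)-1,15-bis[(tert-butyldimethylsilyl)oxy]-6,10,14-trimethylpentadeca-5,9,13-trien-2-one F3. Wittig reaction with the ylide from (3-hydroxypropyl)triphenylphosphonium bromide (NaN(SiMe3)2, 2 equiv per salt, THF) gives (3Z,7E,11E,15E)-17-[(tert-butyldimethylsilyl)oxy]-4-{[(tert-butyldimethylsilyl)oxy]methyl}-8,12,16-trimethylheptadeca-3,7,11,15-tetraen-1-ol F4. Dess–Martin periodinane buffered with NaHCO3 gives (3Z,7E,11E,15E)-17-[(tert-butyldimethylsilyl)oxy]-4-{[(tert-butyldimethylsilyl)oxy]methyl}-8,12,16-trimethylheptadeca-3,7,11,15-tetraenal F5. Coupling with 11 under the conditions of step 6 gives (5R)-5-[(2Z,6E,10E,14E)-16-[(tert-butyldimethylsilyl)oxy]-3-{[(tert-butyldimethylsilyl)oxy]methyl}-7,11,15-trimethylhexadeca-2,6,10,14-tetraen-1-yl]-4-(hydroxymethyl)furan-2(5H)-one F6. The conditions of step 7 remove both silyl groups and the route is rejoined at 15.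

Step 2. The risk is that the three unactivated trisubstituted olefins of 4 are poorly distinguished, with over-oxidation to the enal. The fallback sets out from bromide 2, moves the oxidation to a substrate on which it is established, and makes the C8–C9 bond by π-allyl chemistry. KOAc in DMF gives (2E,6E)-3,7,11-trimethyldodeca-2,6,10-trien-1-yl acetate F7. SeO2/t-BuOOH, with the proximal olefin deactivated by the allylic acetate, gives (2E,6E,10E)-12-hydroxy-3,7,11-trimethyldodeca-2,6,10-trien-1-yl acetate F8. Pd(PPh3)4-catalysed allylation of the potassium enolate of 1 (KN(SiMe3)2, BEt3; 2.5 equiv, one equivalent serving to deprotonate the hydroxyl) attacks the unhindered allyl terminus with retention of olefin geometry, and the route is rejoined at 5.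

**Further compounds**

F1 | step 6 | methyl (4R,6Z,10E,14E,18E)-7-{[(tert-butyldimethylsilyl)oxy]methyl}-4,20-dihydroxy-11,15,19-trimethylicosa-6,10,14,18-tetraen-2-ynoate | C/C(=C\CC/C(C)=C/CC/C(C)=C/CC/C(=C/C[C@@H](O)C#CC(=O)OC)CO[Si](C)(C)C(C)(C)C)CO
F2 | step 6 | (5R)-5-[(2Z,6E,10E,14E)-3-{[(tert-butyldimethylsilyl)oxy]methyl}-16-hydroxy-7,11,15-trimethylhexadeca-2,6,10,14-tetraen-1-yl]-4-[(methoxymethoxy)methyl]furan-2(5H)-one | C/C(=C\CC/C(C)=C/CC/C(C)=C/CC/C(=C/C[C@H]1OC(=O)C=C1COCOC)CO[Si](C)(C)C(C)(C)C)CO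
F3 | step 4 | (5E,9E,13E)-1,15-bis[(tert-butyldimethylsilyl)oxy]-6,10,14-trimethylpentadeca-5,9,13-trien-2-one | C/C(=C\CC/C(C)=C/CC/C(C)=C/CCC(=O)CO[Si](C)(C)C(C)(C)C)CO[Si](C)(C)C(C)(C)C
F4 | step 4 | (3Z,7E,11E,15E)-17-[(tert-butyldimethylsilyl)oxy]-4-{[(tert-butyldimethylsilyl)oxy]methyl}-8,12,16-trimethylheptadeca-3,7,11,15-tetraen-1-ol | C/C(=C\CC/C(C)=C/CC/C(C)=C/CC/C(=C/CCO)CO[Si](C)(C)C(C)(C)C)CO[Si](C)(C)C(C)(C)C
F5 | step 4 | (3Z,7E,11E,15E)-17-[(tert-butyldimethylsilyl)oxy]-4-{[(tert-butyldimethylsilyl)oxy]methyl}-8,12,16-trimethylheptadeca-3,7,11,15-tetraenal | C/C(=C\CC/C(C)=C/CC/C(C)=C/CC/C(=C/CC=O)CO[Si](C)(C)C(C)(C)C)CO[Si](C)(C)C(C)(C)C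
F6 | step 4 | (5R)-5-[(2Z,6E,10E,14E)-16-[(tert-butyldimethylsilyl)oxy]-3-{[(tert-butyldimethylsilyl)oxy]methyl}-7,11,15-trimethylhexadeca-2,6,10,14-tetraen-1-yl]-4-(hydroxymethyl)furan-2(5H)-one | C/C(=C\CC/C(C)=C/CC/C(C)=C/CC/C(=C/C[C@H]1OC(=O)C=C1CO)CO[Si](C)(C)C(C)(C)C)CO[Si](C)(C)C(C)(C)C
F7 | step 2 | (2E,6E)-3,7,11-trimethyldodeca-2,6,10-trien-1-yl acetate | CC(C)=CCC/C(C)=C/CC/C(C)=C/COC(C)=O
F8 | step 2 | (2E,6E,10E)-12-hydroxy-3,7,11-trimethyldodeca-2,6,10-trien-1-yl acetate | C/C(=C\CC/C(C)=C/CC/C(C)=C/COC(C)=O)CO
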